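**Retrosynthetic overview**

1. The target is opened at the C6–O lactone bond (Mitsunobu closure with inversion) to a 3-oxo-6-hydroxy-4Z seco acid. This comes by Kornblum–DeLaMare opening of a C3–C6 endoperoxide, made by [4+2] addition of singlet oxygen to the (3Z,5Z)-diene of the ten-membered carbocycle, which already carries the 1,2-oxirane, the C8 tiglate and the C7 acrylate.
2. The feature on which the plan rests is the C3(=O)–C4(CH3)=C5–C6(O) unit of the ten-membered ring with C3 and C6 cis on C4=C5, which is the ring-opened form of a 3,6-dihydro-1,2-dioxine bridging C3 and C6.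
3. The carbocycle comes from an intramolecular Stille coupling at C4–C5 (Z-vinyl iodide plus Z-vinylstannane); the C7–C8 bond comes from an asymmetric chromium-catalysed 2-(alkoxycarbonyl)allylation of a C8 aldehyde with a stannylated dienyl bromide.
4. The aldehyde derives from (S)-2-methylglycidol (C10), a Sharpless epoxidation (C1, C2) and a Z-selective iodo-olefination (C3=C4); the bromide derives from propargyl alcohol and a propiolate.
5. Ring order: oxirane (step 4), ten-membered carbocycle (step 15), 1,2-dioxine (step 16, opened in step 17), γ-lactone (step 19).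

Key step: step 16

Assumption: the SMILES is read as a cis-fused 12,6-lactone (O6, C11 and O8 on one ring face), a trans 1,2-oxirane and 1,3-anti oxygens at C8/C10; germacrane numbering is used (ring C1–C10, acrylate C11–C13, C14 on C10, C15 on C4), and (S)-2-methylglycidol is taken as commercial.

**Route**

Step 1
Reactants: 1 (S)-2-methylglycidol
Product: 2 (R)-2-methylpent-4-ene-1,2-diol
Conditions: CH2=CHMgBr, CuI (10 mol %), THF, −30 → 0 °C
Reagents that add atoms: vinylmagnesium bromide, C=C[Mg]Br
Why: Copper-catalysed Grignard opening of the 2,2-disubstituted epoxide occurs at the unsubstituted CH2 (SN2), so the quaternary carbinol C10 is carried over unchanged from the chiral starting material.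

Step 2
Reactants: 2 (R)-2-methylpent-4-ene-1,2-diol
Product: 4 ethyl (R,E)-4-hydroxy-4-methylhepta-2,6-dienoate, via (R)-2-hydroxy-2-methylpent-4-enal 3 (not isolated)
Conditions: (COCl)2, DMSO, CH2Cl2, −78 °C; Et3N; then Ph3P=CHCO2Et, −78 °C → rt
Reagents that add atoms: ethyl (triphenylphosphoranylidene)acetate, CCOC(=O)C=P(c1ccccc1)(c1ccccc1)c1ccccc1
Why: Swern oxidation can only touch the primary alcohol, and the non-enolisable α-hydroxy aldehyde is trapped in the same flask by a stabilised Wittig ylide, which should give the E-enoate.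

Step 3
Reactants: 4 ethyl (R,E)-4-hydroxy-4-methylhepta-2,6-dienoate
Product: 5 (R,E)-4-methylhepta-2,6-diene-1,4-diol
Conditions: i-Bu2AlH (3.5 equiv), CH2Cl2, −78 °C
Reagents that add atoms: none
Why: 1,2-Reduction of the conjugated ester by the aluminium hydride gives the allylic alcohol; the isolated terminal alkene is inert.

Step 4
Reactants: 5 (R,E)-4-methylhepta-2,6-diene-1,4-diol
Product: 6 [(2S,3R)-3-[(2R)-2-hydroxypent-4-en-2-yl]oxiran-2-yl]methanol
Conditions: Ti(OiPr)4 (10 mol %), L-(+)-diethyl tartrate (12 mol %), t-BuOOH, 4 Å MS, CH2Cl2, −20 °C; non-basic work-up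
Reagents that add atoms: tert-butyl hydroperoxide, CC(C)(C)OO
Why: Sharpless asymmetric epoxidation of the E primary allylic alcohol; the L-(+)-tartrate catalyst sets both oxirane centres (C1 and C2 of the target) by reagent control, and the monosubstituted alkene is not epoxidised.

Step 5
Reactants: 6 [(2S,3R)-3-[(2R)-2-hydroxypent-4-en-2-yl]oxiran-2-yl]methanol
Product: 7 (2R,3R)-3-[(2R)-2-hydroxypent-4-en-2-yl]oxirane-2-carbaldehyde
Conditions: TEMPO (10 mol %), PhI(OAc)2, CH2Cl2, 0 °C → rt
Reagents that add atoms: none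
Why: Oxoammonium (TEMPO) oxidation converts the primary alcohol into the aldehyde; the tertiary alcohol and the oxirane are not affected.

Step 6
Reactants: 7 (2R,3R)-3-[(2R)-2-hydroxypent-4-en-2-yl]oxirane-2-carbaldehyde
Product: 8 (2R)-2-[(2R,3S)-3-[(1Z)-2-iodoprop-1-en-1-yl]oxiran-2-yl]pent-4-en-2-ol
Conditions: [Ph3PEt]I, n-BuLi, THF, rt; I2, −78 °C; NaN(SiMe3)2, −20 °C; then 7, −78 °C
Reagents that add atoms: ethyltriphenylphosphonium iodide, CC[P+](c1ccccc1)(c1ccccc1)c1ccccc1.[I-]; iodine, [I][I]
Why: Stork–Zhao-type Wittig olefination with the α-iodo ylide gives the Z-2-iodoalkene through the kinetic cis-oxaphosphetane, which fixes the later C3=C4 geometry (C2 and iodine cis).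

Step 7
Reactants: 8 (2R)-2-[(2R,3S)-3-[(1Z)-2-iodoprop-1-en-1-yl]oxiran-2-yl]pent-4-en-2-ol
Product: 9 (3R)-3-hydroxy-3-[(2R,3S)-3-[(1Z)-2-iodoprop-1-en-1-yl]oxiran-2-yl]butanal
Conditions: OsO4 (2 mol %), NaIO4, 2,6-lutidine, dioxane/H2O 3:1, rt
Reagents that add atoms: sodium periodate, [Na+].[O-]I(=O)(=O)=O
Why: Lemieux–Johnson cleavage; OsO4 should dihydroxylate the unhindered monosubstituted alkene in preference to the electron-poor trisubstituted vinyl iodide, and periodate cleaves the diol to the C8 aldehyde.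

Step 8
Reactants: 10 propiolic acid, 11 2-(trimethylsilyl)ethanol
Product: 12 2-(trimethylsilyl)ethyl propiolate
Conditions: DCC, DMAP (5 mol %), CH2Cl2, −20 → 0 °C
Reagents that add atoms: none
Why: Steglich esterification at low temperature installs an ester that fluoride can later remove without hydrolysis.

Step 9
Reactants: 13 propargyl alcohol
Product: 15 (Z)-3-(tributylstannyl)prop-2-en-1-ol, via cyclic lithium vinylalanate 14 (not isolated)
Conditions: LiAlH4, THF, 0 °C → rt; then Bu3SnOTf, −78 °C
Reagents that add atoms: tributyltin trifluoromethanesulfonate, CCCC[Sn](CCCC)(CCCC)OS(=O)(=O)C(F)(F)F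
Why: Hydroxyl-directed trans-hydroalumination gives a five-membered vinylalanate, and aluminium-to-tin exchange with retention gives the Z-vinylstannane.

Step 10
Reactants: 15 (Z)-3-(tributylstannyl)prop-2-en-1-ol
Product: 16 (Z)-3-(tributylstannyl)prop-2-enal
Conditions: MnO2 (activated), CH2Cl2, 0 °C, used at once
Reagents that add atoms: none
Why: Allylic oxidation with MnO2 is neutral, and immediate use of the enal limits Z-to-E isomerisation.

Step 11
Reactants: 12 2-(trimethylsilyl)ethyl propiolate, 16 (Z)-3-(tributylstannyl)prop-2-enal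
Product: 18 2-(trimethylsilyl)ethyl (4Z)-3-hydroxy-2-methylidene-5-(tributylstannyl)pent-4-enoate (racemic), via vinylalane 17 (not isolated)
Conditions: 12, i-Bu2AlH, N-methylmorpholine N-oxide, THF, 0 °C; then 16, 0 °C → rt
Reagents that add atoms: none
Why: Conjugate hydroalumination of the propiolate gives the α-(alkoxycarbonyl)vinylalane, which adds 1,2 to the enal (vinylalumination) and gives the Baylis–Hillman-type adduct without an amine catalyst that would isomerise the Z-enal; the carbinol centre is removed in step 12.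

Step 12
Reactants: 18 2-(trimethylsilyl)ethyl (4Z)-3-hydroxy-2-methylidene-5-(tributylstannyl)pent-4-enoate
Product: 20 2-(trimethylsilyl)ethyl (2Z,4Z)-2-(bromomethyl)-5-(tributylstannyl)penta-2,4-dienoate, via allylic mesylate 19 (not isolated)
Conditions: MeSO2Cl, Et3N, CH2Cl2, −40 °C; then LiBr, THF, 0 °C
Reagents that add atoms: lithium bromide, [Li+].[Br-]
Why: Mesylation followed by SN2' displacement with bromide (allylic transposition) gives the conjugated primary bromide; the 2Z isomer, with the alkenyl group trans to the ester, is the thermodynamically preferred one, and the neutral conditions spare the vinylstannane.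

Step 13
Reactants: 9 (3R)-3-hydroxy-3-[(2R,3S)-3-[(1Z)-2-iodoprop-1-en-1-yl]oxiran-2-yl]butanal, 20 2-(trimethylsilyl)ethyl (2Z,4Z)-2-(bromomethyl)-5-(tributylstannyl)penta-2,4-dienoate
Product: 22 2-(trimethylsilyl)ethyl (3R,4R,6R)-4,6-dihydroxy-6-[(2R,3S)-3-[(1Z)-2-iodoprop-1-en-1-yl]oxiran-2-yl]-2-methylidene-3-[(1Z)-2-(tributylstannyl)ethenyl]heptanoate, via allylchromium species 21 (not isolated)
Conditions: CrCl2 (10 mol %), chiral 1,8-bis(4-isopropyl-4,5-dihydrooxazol-2-yl)-3,6-diphenylcarbazole ligand (12 mol %, the enantiomer that directs addition to the Si face of the aldehyde), Mn powder, Cp2ZrCl2, i-Pr2NEt, THF, 0 °C → rt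
Reagents that add atoms: none
Why: Catalytic asymmetric Nozaki–Hiyama–Kishi 2-(alkoxycarbonyl)allylation; the allylchromium reagent reacts at its γ-carbon (C7) through a chair transition state, and its fixed geometry (C6 cis to CH2Cr) should give the C7/C8 syn, cis-lactone-type pair. The ligand selects the aldehyde face so that C8 becomes R, anti to the C10 carbinol, whose own bias from a β-quaternary centre is weak. Chromium without nickel does not insert into the vinyl iodide.

Step 14
Reactants: 22 the diol ester of step 13, 23 tiglic acid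
Product: 25 2-(trimethylsilyl)ethyl (3R,4R,6R)-6-hydroxy-6-[(2R,3S)-3-[(1Z)-2-iodoprop-1-en-1-yl]oxiran-2-yl]-2-methylidene-4-[(2E)-2-methylbut-2-enoyl]oxy-3-[(1Z)-2-(tributylstannyl)ethenyl]heptanoate, via mixed anhydride 24 (not isolated)
Conditions: 23, 2,4,6-trichlorobenzoyl chloride, Et3N, THF, rt; then 22, DMAP, toluene, rt
Reagents that add atoms: none
Why: Yamaguchi esterification acylates the secondary C8 alcohol; the tertiary C10 alcohol does not react under these conditions and the E geometry of the tiglate is kept.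

Step 15
Reactants: 25 the tiglate of step 14
Product: 26 2-(trimethylsilyl)ethyl (1R,2S,3Z,5Z,7R,8R,10R)-1,2-epoxy-10-hydroxy-8-tigloyloxygermacra-3,5,11(13)-trien-12-oate
Conditions: Pd(PPh3)4 (10 mol %), copper thiophene-2-carboxylate (CuTC), [NBu4][Ph2PO2], DMF, rt, 1 mM
Reagents that add atoms: none
Why: Intramolecular Stille coupling joins C4 and C5 with retention at both alkenes and so closes the ten-membered ring as the 3Z,5Z diene; the copper-carboxylate/phosphinate variant runs at room temperature without fluoride, which suits the vinyl oxirane and the silylethyl ester.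

Step 16
Reactants: 26 the macrocyclic (3Z,5Z)-diene of step 15, 27 dioxygen
Product: 28 2-(trimethylsilyl)ethyl (1R,2R,3S,6R,7R,8R,10R)-1,2-epoxy-3,6-epidioxy-10-hydroxy-8-tigloyloxygermacra-4,11(13)-dien-12-oate
Conditions: O2, tetraphenylporphyrin (1 mol %), visible light (LED), CH2Cl2, −30 °C
Reagents that add atoms: none
Why: Sensitised singlet oxygen adds suprafacially across C3 and C6 of the s-cis diene in a concerted [4+2] cycloaddition, forming both C–O bonds on one face. The closest known reaction type is the photooxygenation of cyclic 1,3-dienes (medium-ring cis,cis-dienes included) to bicyclic endoperoxides. The six-membered 3,6-dihydro-1,2-dioxine ring is closed by this cycloaddition itself, which bridges the carbocycle and locks C4=C5 as Z. C3 and C6 are set together by the face of attack, and this is controlled by allylic 1,3-strain at C7: H7 lies in the diene plane, ring carbon C8 (and with it the C9–C10–C1 chain) covers one face and the acrylate leans out on the other, so oxygen should enter on the face not spanned by the ring and give the (3S,6R) adduct. In this adduct the C6–O bond is trans to the C7 acrylate, which is why the lactone is later closed with inversion; the oxirane oxygen at C2 is small enough to accept the in-plane position that this conformer asks of it. The step needs cycloaddition to outrun the Schenck ene reaction and attack on other alkenes, and the substrate secures this because the crowded side of C3=C4 carries only an oxirane C–H (no abstractable allylic hydrogen at C2), the C15 methyl sits on the disfavoured side, and the tiglate and acrylate alkenes are electron-poor.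

Step 17
Reactants: 28 the endoperoxide of step 16
Product: 29 2-(trimethylsilyl)ethyl (1R,2R,4Z,6R,7S,8R,10R)-1,2-epoxy-6,10-dihydroxy-3-oxo-8-tigloyloxygermacra-4,11(13)-dien-12-oate
Conditions: Et3N, CH2Cl2, 0 °C → rt
Reagents that add atoms: none
Why: Kornblum–DeLaMare rearrangement; the amine removes H3, which is α to the oxirane and less hindered than H6, the O–O bond breaks, and the C3 ketone and C6 alcohol result with C4=C5 held Z. The bulky silylethyl ester, trans to the C6 hydroxyl, should not lactonise.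

Step 18
Reactants: 29 the hydroxy enone ester of step 17
Product: 30 (1R,2R,4Z,6R,7S,8R,10R)-1,2-epoxy-6,10-dihydroxy-3-oxo-8-tigloyloxygermacra-4,11(13)-dien-12-oic acid
Conditions: tris(dimethylamino)sulfonium difluorotrimethylsilicate, DMF, 0 °C; pH 5 phosphate buffer
Reagents that add atoms: none
Why: Fluoride-induced β-elimination of the 2-(trimethylsilyl)ethyl ester frees the acid without hydrolysis, so the tiglate, the epoxy ketone and the enone are spared.

Step 19
Reactants: 30 the hydroxy acid of step 18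
Product: 31 (1R,2R,4Z,6S,7R,8R,10R)-1,2-epoxy-10-hydroxy-3-oxo-8-tigloyloxygermacra-4,11(13)-dien-12,6-olide (CNP0383091.1)
Conditions: PPh3, diisopropyl azodicarboxylate, THF (5 mM), 0 °C
Reagents that add atoms: none
Why: Mitsunobu lactonisation; the C6 alcohol is activated as its alkoxyphosphonium ion and displaced by the C12 carboxylate in a 5-exo-tet SN2 step, so C6 is inverted from R to S and the cis-fused α-methylene lactone forms. The tertiary alcohol is inert.

**Compound list**

1 | (S)-2-methylglycidol | OC[C@]1(C)OC1 | starting material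
2 | (R)-2-methylpent-4-ene-1,2-diol | OC[C@](C)(O)CC=C | intermediate
3 | (R)-2-hydroxy-2-methylpent-4-enal | O=C[C@](C)(O)CC=C | intermediate
4 | ethyl (R,E)-4-hydroxy-4-methylhepta-2,6-dienoate | CCOC(=O)/C=C/[C@](C)(O)CC=C | intermediate
5 | (R,E)-4-methylhepta-2,6-diene-1,4-diol | OC/C=C/[C@](C)(O)CC=C | intermediate
6 | [(2S,3R)-3-[(2R)-2-hydroxypent-4-en-2-yl]oxiran-2-yl]methanol | OC[C@@H]1O[C@H]1[C@](C)(O)CC=C | intermediate
7 | (2R,3R)-3-[(2R)-2-hydroxypent-4-en-2-yl]oxirane-2-carbaldehyde | O=C[C@@H]1O[C@H]1[C@](C)(O)CC=C | intermediate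
8 | (2R)-2-[(2R,3S)-3-[(1Z)-2-iodoprop-1-en-1-yl]oxiran-2-yl]pent-4-en-2-ol | I/C(C)=C\[C@@H]1O[C@H]1[C@](C)(O)CC=C | intermediate
9 | (3R)-3-hydroxy-3-[(2R,3S)-3-[(1Z)-2-iodoprop-1-en-1-yl]oxiran-2-yl]butanal | O=CC[C@@](C)(O)[C@@H]1O[C@H]1/C=C(/C)I | intermediate
10 | propiolic acid | C#CC(=O)O | starting material
11 | 2-(trimethylsilyl)ethanol | OCC[Si](C)(C)C | starting material
12 | 2-(trimethylsilyl)ethyl propiolate | C#CC(=O)OCC[Si](C)(C)C | intermediate
13 | propargyl alcohol | C#CCO | starting material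
14 | lithium 2,2-dihydrido-2,5-dihydro-1,2-oxaaluminol-2-uide (cyclic vinylalanate) | [Li+].[AlH2-]1OCC=C1 | intermediate
15 | (Z)-3-(tributylstannyl)prop-2-en-1-ol | OC/C=C\[Sn](CCCC)(CCCC)CCCC | intermediate
16 | (Z)-3-(tributylstannyl)prop-2-enal | O=C/C=C\[Sn](CCCC)(CCCC)CCCC | intermediate
17 | 2-(trimethylsilyl)ethyl 2-(diisobutylalumanyl)prop-2-enoate | C=C([Al](CC(C)C)CC(C)C)C(=O)OCC[Si](C)(C)C | intermediate
18 | 2-(trimethylsilyl)ethyl (4Z)-3-hydroxy-2-methylidene-5-(tributylstannyl)pent-4-enoate (racemic) | C=C(C(=O)OCC[Si](C)(C)C)C(O)/C=C\[Sn](CCCC)(CCCC)CCCC | intermediate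
19 | 2-(trimethylsilyl)ethyl (4Z)-3-(methylsulfonyloxy)-2-methylidene-5-(tributylstannyl)pent-4-enoate (racemic) | C=C(C(=O)OCC[Si](C)(C)C)C(OS(C)(=O)=O)/C=C\[Sn](CCCC)(CCCC)CCCC | intermediate
20 | 2-(trimethylsilyl)ethyl (2Z,4Z)-2-(bromomethyl)-5-(tributylstannyl)penta-2,4-dienoate | BrC/C(C(=O)OCC[Si](C)(C)C)=C\C=C/[Sn](CCCC)(CCCC)CCCC | intermediate
21 | dichloro[(2Z,4Z)-2-[2-(trimethylsilyl)ethoxycarbonyl]-5-(tributylstannyl)penta-2,4-dien-1-yl]chromium (ligand and solvent omitted) | Cl[Cr](Cl)C/C(C(=O)OCC[Si](C)(C)C)=C\C=C/[Sn](CCCC)(CCCC)CCCC | intermediate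
22 | 2-(trimethylsilyl)ethyl (3R,4R,6R)-4,6-dihydroxy-6-[(2R,3S)-3-[(1Z)-2-iodoprop-1-en-1-yl]oxiran-2-yl]-2-methylidene-3-[(1Z)-2-(tributylstannyl)ethenyl]heptanoate | C=C(C(=O)OCC[Si](C)(C)C)[C@@H](/C=C\[Sn](CCCC)(CCCC)CCCC)[C@H](O)C[C@@](C)(O)[C@@H]1O[C@H]1/C=C(/C)I | intermediate
23 | tiglic acid | C/C=C(\C)C(=O)O | starting material
24 | tiglic 2,4,6-trichlorobenzoic anhydride | C/C=C(\C)C(=O)OC(=O)c1c(Cl)cc(Cl)cc1Cl | intermediate
25 | 2-(trimethylsilyl)ethyl (3R,4R,6R)-6-hydroxy-6-[(2R,3S)-3-[(1Z)-2-iodoprop-1-en-1-yl]oxiran-2-yl]-2-methylidene-4-[(2E)-2-methylbut-2-enoyl]oxy-3-[(1Z)-2-(tributylstannyl)ethenyl]heptanoate | C=C(C(=O)OCC[Si](C)(C)C)[C@@H](/C=C\[Sn](CCCC)(CCCC)CCCC)[C@H](OC(=O)/C(C)=C/C)C[C@@](C)(O)[C@@H]1O[C@H]1/C=C(/C)I | intermediate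
26 | 2-(trimethylsilyl)ethyl (1R,2S,3Z,5Z,7R,8R,10R)-1,2-epoxy-10-hydroxy-8-tigloyloxygermacra-3,5,11(13)-trien-12-oate | C=C(C(=O)OCC[Si](C)(C)C)[C@H]1/C=C\C(C)=C/[C@@H]2O[C@H]2[C@](C)(O)C[C@H]1OC(=O)/C(C)=C/C | intermediate
27 | dioxygen (used as sensitised singlet oxygen) | O=O | starting material
28 | 2-(trimethylsilyl)ethyl (1R,2R,3S,6R,7R,8R,10R)-1,2-epoxy-3,6-epidioxy-10-hydroxy-8-tigloyloxygermacra-4,11(13)-dien-12-oate | C=C(C(=O)OCC[Si](C)(C)C)[C@H]1[C@H]2C=C(C)[C@H](OO2)[C@@H]3O[C@H]3[C@](C)(O)C[C@H]1OC(=O)/C(C)=C/C | intermediate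
29 | 2-(trimethylsilyl)ethyl (1R,2R,4Z,6R,7S,8R,10R)-1,2-epoxy-6,10-dihydroxy-3-oxo-8-tigloyloxygermacra-4,11(13)-dien-12-oate | C=C(C(=O)OCC[Si](C)(C)C)[C@H]1[C@H](O)/C=C(/C)C(=O)[C@@H]2O[C@H]2[C@](C)(O)C[C@H]1OC(=O)/C(C)=C/C | intermediate
30 | (1R,2R,4Z,6R,7S,8R,10R)-1,2-epoxy-6,10-dihydroxy-3-oxo-8-tigloyloxygermacra-4,11(13)-dien-12-oic acid | C=C(C(=O)O)[C@H]1[C@H](O)/C=C(/C)C(=O)[C@@H]2O[C@H]2[C@](C)(O)C[C@H]1OC(=O)/C(C)=C/C | intermediate
31 | (1R,2R,4Z,6S,7R,8R,10R)-1,2-epoxy-10-hydroxy-3-oxo-8-tigloyloxygermacra-4,11(13)-dien-12,6-olide (CNP0383091.1) | C=C1C(=O)O[C@H]2/C=C(/C)C(=O)[C@@H]3O[C@H]3[C@](C)(O)C[C@@H](OC(=O)/C(C)=C/C)[C@@H]12 | target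

**Step count and risks**

Total step count: 19. Longest linear sequence: 14 steps (steps 1–7, then 13–19); the stannane branch (steps 9–12) joins at step 13, and step 8 feeds step 11.

Steps most likely to fail:

Step 16 (photooxygenation). The twisted Z,Z-diene may cycloadd slowly, and the facial selectivity may be poor or reversed, because the two allylic centres C2 and C7 favour opposite placements of the ring chain. The fallback sets out from 26 and returns at 31. If oxygen enters on the other face, the product is 2-(trimethylsilyl)ethyl (1R,2R,3R,6S,7R,8R,10R)-1,2-epoxy-3,6-epidioxy-10-hydroxy-8-tigloyloxygermacra-4,11(13)-dien-12-oate F1. Amine treatment as in step 17 would give 2-(trimethylsilyl)ethyl (1R,2R,4Z,6S,7S,8R,10R)-1,2-epoxy-6,10-dihydroxy-3-oxo-8-tigloyloxygermacra-4,11(13)-dien-12-oate F2, whose C6 hydroxyl is cis to the C7 ester. The lactone is then closed by acyl transfer with retention at C6 (catalytic DBU in CH2Cl2, loss of 2-(trimethylsilyl)ethanol) instead of by alkylative closure with inversion; this gives 31 and replaces steps 18 and 19.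

Step 15 (Stille macrocyclisation). Oligomerisation may win over closure of the strained ten-membered ring, the stannane may be lost by protodestannylation, or zerovalent palladium may ionise the vinyl oxirane. The fallback sets out from 9 and 18 and returns at 26; it closes the ring at C7–C8 instead of C4–C5. Intermolecular Stille coupling of 9 with 18 under the conditions of step 15 (no dilution needed) would give 2-(trimethylsilyl)ethyl (4Z,6Z,9R)-3,9-dihydroxy-7-methyl-2-methylidene-9-[(2R,3S)-3-... ]-type dienyl carbinol aldehyde, drawn below as the acyclic C4–C5-coupled hydroxy aldehyde F3. Mesylation and bromide displacement as in step 12 would give the acyclic dienyl allylic bromide aldehyde F4. An intramolecular Nozaki–Hiyama–Kishi allylation (CrCl2, THF, high dilution) would close the ring to the macrocyclic C8 alcohol F5, with the C7/C8 diastereomers to be separated if substrate control is incomplete. Yamaguchi esterification of F5 with 23 gives 26.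

Step 19 (Mitsunobu lactonisation). Activation of the carboxyl instead of the alcohol (acyloxyphosphonium path), or participation of the cis C3 carbonyl, would close the lactone with retention; elimination toward C7 is a further side path. The fallback sets out from 29 and returns at 31; it activates C6 before the carboxylate exists. Methanesulfonic anhydride and pyridine (no chloride present) would convert 29 into 2-(trimethylsilyl)ethyl (1R,2R,4Z,6R,7R,8R,10R)-1,2-epoxy-10-hydroxy-6-(methylsulfonyloxy)-3-oxo-8-tigloyloxygermacra-4,11(13)-dien-12-oate F6. Tris(dimethylamino)sulfonium difluorotrimethylsilicate then unmasks the carboxylate, which can only displace the mesylate by SN2 with inversion, giving 31.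

Further compounds

F1 | step 16 | 2-(trimethylsilyl)ethyl (1R,2R,3R,6S,7R,8R,10R)-1,2-epoxy-3,6-epidioxy-10-hydroxy-8-tigloyloxygermacra-4,11(13)-dien-12-oate | C=C(C(=O)OCC[Si](C)(C)C)[C@H]1[C@@H]2C=C(C)[C@@H](OO2)[C@@H]3O[C@H]3[C@](C)(O)C[C@H]1OC(=O)/C(C)=C/C
F2 | step 16 | 2-(trimethylsilyl)ethyl (1R,2R,4Z,6S,7S,8R,10R)-1,2-epoxy-6,10-dihydroxy-3-oxo-8-tigloyloxygermacra-4,11(13)-dien-12-oate | C=C(C(=O)OCC[Si](C)(C)C)[C@H]1[C@@H](O)/C=C(/C)C(=O)[C@@H]2O[C@H]2[C@](C)(O)C[C@H]1OC(=O)/C(C)=C/C
F3 | step 15 | acyclic C4–C5-coupled hydroxy aldehyde (3Z,5Z-diene, C7 carbinol racemic, C8 aldehyde, 1,2-oxirane and C10 carbinol as in 9) | O=CC[C@@](C)(O)[C@@H]1O[C@H]1/C=C(C)\C=C/C(O)C(=C)C(=O)OCC[Si](C)(C)C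
F4 | step 15 | acyclic dienyl allylic bromide aldehyde (C13 bromide, 3Z,5Z,7(11)Z-triene, C8 aldehyde) | O=CC[C@@](C)(O)[C@@H]1O[C@H]1/C=C(C)\C=C/C=C(\CBr)C(=O)OCC[Si](C)(C)C
F5 | step 15 | 2-(trimethylsilyl)ethyl (1R,2S,3Z,5Z,7R,8R,10R)-1,2-epoxy-8,10-dihydroxygermacra-3,5,11(13)-trien-12-oate | C=C(C(=O)OCC[Si](C)(C)C)[C@H]1/C=C\C(C)=C/[C@@H]2O[C@H]2[C@](C)(O)C[C@H]1O
F6 | step 19 | 2-(trimethylsilyl)ethyl (1R,2R,4Z,6R,7R,8R,10R)-1,2-epoxy-10-hydroxy-6-(methylsulfonyloxy)-3-oxo-8-tigloyloxygermacra-4,11(13)-dien-12-oate | C=C(C(=O)OCC[Si](C)(C)C)[C@H]1[C@H](OS(C)(=O)=O)/C=C(/C)C(=O)[C@@H]2O[C@H]2[C@](C)(O)C[C@H]1OC(=O)/C(C)=C/C
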